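## Retrosynthetic overview
1. Target 26 ⇒ macrocyclic trans-γ-lactone 21: the C9 acetate and the C15=C17 methylene (Mannich reaction, then elimination) are put on last.
2. 21 ⇒ 19: the 14-membered ring is closed at C12–C13 by an intramolecular B-alkyl Suzuki coupling of a C1-vinyl group with an (E)-alkenyl iodide.
3. 19 ⇒ enal 11 + succinyl imide 14: the C1–C2 bond, both ring-fusion stereocentres and the lactone come from one intermolecular Evans syn-aldol/lactonisation, which joins the two fragments.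
4. 11 ⇒ geraniol 1: SeO2 oxidation (C9), asymmetric propargylation (C9 stereocentre), alkyne methylation, hydrozirconation–iodination (C11=C12–I).
5. Ring order: γ-lactone first (step 11), 14-membered carbocycle second (step 15).

Assumption: locants C1–C17 are cembrane locants (C1/C2 ring fusion, C9 carbinol, C17 exocyclic CH2); deprotonated forms and O–B/O–metal species that exist only until work-up are not numbered; CIP descriptors are those of each compound as drawn, so they can change along the route while the spatial arrangement stays that of the target.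

## Route

Step 1
Reactants: 1 geraniol
Product: 2 geranyl PMB ether
Conditions: NaH, PMBCl, Bu4NI (cat.), THF/DMF, 0 °C→rt
Reagents that add atoms: 4-methoxybenzyl chloride COc1ccc(CCl)cc1
Why: Williamson ether synthesis on the primary allylic alkoxide; PMB survives SeO2, n-BuLi and Schwartz reagent and is later removed oxidatively next to a TBS ether.

Step 2
Reactants: 2 geranyl PMB ether
Product: 3 (2E,6E)-8-PMBO-2,6-dimethylocta-2,6-dien-1-ol
Conditions: SeO2 (cat.), t-BuOOH, salicylic acid (cat.), CH2Cl2, rt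
Reagents that add atoms: selenium dioxide O=[Se]=O; tert-butyl hydroperoxide CC(C)(C)OO
Why: Sharpless SeO2 allylic oxidation (ene reaction then [2,3]-shift) attacks the E-methyl of the more electron-rich terminal alkene and gives the (E)-allylic alcohol, placing oxygen on C9.

Step 3
Reactants: 3 (2E,6E)-8-PMBO-2,6-dimethylocta-2,6-dien-1-ol
Product: 4 (2E,6E)-8-PMBO-2,6-dimethylocta-2,6-dienal
Conditions: MnO2, CH2Cl2, rt
Reagents that add atoms: none
Why: MnO2 allylic oxidation gives the (E)-enal chemoselectively without alkene isomerisation.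

Step 4
Reactants: 4 (2E,6E)-8-PMBO-2,6-dimethylocta-2,6-dienal
Product: 5 (R)-homopropargylic alcohol
Conditions: allenyl-Bpin, (R)-TRIP (5 mol%), 4 Å MS, toluene, 0 °C; aq. work-up
Reagents that add atoms: allenylboronic acid pinacol ester C=C=CB1OC(C)(C)C(C)(C)O1
Why: chiral phosphoric-acid-catalysed carbonyl propargylation (allenylboronate SE2′ addition through a closed six-membered transition state, the propargyl counterpart of allylboration); (R)-TRIP is expected to direct Re-face attack, by analogy with aryl and other α,β-unsaturated aldehydes, setting C9 as R.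

Step 5
Reactants: 5 (R)-homopropargylic alcohol
Product: 6 TBS ether of 5
Conditions: TBSCl, imidazole, DMF, rt
Reagents that add atoms: tert-butyldimethylsilyl chloride CC(C)(C)[Si](C)(C)Cl
Why: standard silylation of the secondary allylic alcohol; the C9 configuration is untouched.

Step 6
Reactants: 6 TBS ether of 5
Product: 7 methyl alkyne
Conditions: n-BuLi, THF, −78 °C; MeI, −78 °C→rt
Reagents that add atoms: iodomethane CI
Why: acetylide alkylation; the terminal alkyne C–H is the only acidic site and its lithium salt is methylated to give the C12 methyl group.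

Step 7
Reactants: 7 methyl alkyne
Product: 9 (E)-alkenyl iodide PMB ether, via alkenylzirconocene chloride 8 (not isolated)
Conditions: Cp2Zr(H)Cl (2.5 equiv), THF, 50 °C; I2, 0 °C
Reagents that add atoms: iodine II
Why: Schwartz hydrozirconation is a syn addition that, under equilibrating conditions, puts Zr on the less hindered methyl-bearing carbon (C12); iodinolysis with retention gives the (E)-2-iodoalkene that fixes the 11E geometry.

Step 8
Reactants: 9 (E)-alkenyl iodide PMB ether
Product: 10 allylic alcohol (C2–OH)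
Conditions: DDQ, CH2Cl2/pH 7 buffer, 0 °C
Reagents that add atoms: none
Why: oxidative PMB ether cleavage by DDQ; TBS ether, alkenes and alkenyl iodide are inert.

Step 9
Reactants: 10 allylic alcohol (C2–OH)
Product: 11 (2E)-enal (C2 aldehyde)
Conditions: MnO2, CH2Cl2, rt
Reagents that add atoms: none
Why: MnO2 allylic oxidation gives the geranial-type (E)-enal needed as aldol acceptor.

Step 10
Reactants: 12 (4R)-4-benzyl-1,3-oxazolidin-2-one; 13 methyl 4-chloro-4-oxobutanoate
Product: 14 methyl 4-[(4R)-4-benzyl-2-oxo-1,3-oxazolidin-3-yl]-4-oxobutanoate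
Conditions: n-BuLi, THF, −78 °C; then 13, −78→0 °C
Reagents that add atoms: none
Why: N-acylation of the lithiated oxazolidinone by the acid chloride, which is far more electrophilic than the methyl ester.

Step 11
Reactants: 14 succinyl imide; 11 (2E)-enal
Product: 16 trans-lactone imide, via syn-aldol adduct 15 (not isolated)
Conditions: Bu2BOTf, iPr2NEt, CH2Cl2, 0 °C; 11, −78→0 °C; pH 7 buffer/MeOH/H2O2, 0 °C; PPTS (cat.), CH2Cl2, rt
Reagents that add atoms: none
Why: Evans syn-aldol reaction; the Z-boron enolate of the imide (not the ester) adds through a Zimmerman–Traxler chair on the face opposite the (R)-benzyl group to give the (3R,4S)-syn adduct (C1 and C2), whose hydroxyl closes onto the methyl ester to the trans-β,γ-disubstituted γ-lactone.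

Step 12
Reactants: 16 trans-lactone imide
Product: 17 hydroxymethyl lactone
Conditions: NaBH4, THF/H2O (4:1), 0 °C→rt
Reagents that add atoms: none
Why: reductive cleavage of the auxiliary; borohydride attacks the exocyclic imide carbonyl, which is more electrophilic than the lactone, and releases the oxazolidinone without touching a stereocentre.

Step 13
Reactants: 17 hydroxymethyl lactone
Product: 18 formyl lactone
Conditions: Dess–Martin periodinane, CH2Cl2, 0 °C→rt
Reagents that add atoms: none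
Why: Dess–Martin oxidation is neutral, so the aldehyde is formed without C1 epimerisation or β-elimination of the lactone carboxylate.

Step 14
Reactants: 18 formyl lactone
Product: 19 vinyl lactone
Conditions: Zn, CH2Br2, TiCl4, THF/CH2Cl2, 0 °C→rt
Reagents that add atoms: dibromomethane BrCBr
Why: Takai–Lombardo methylenation; the non-basic gem-dizinc/titanium reagent methylenates the aldehyde without enolising it and leaves the lactone carbonyl alone (this carbon becomes C13).

Step 15
Reactants: 19 vinyl lactone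
Product: 21 macrocyclic trans-lactone, via alkyl-9-BBN borane 20 (not isolated)
Conditions: 9-BBN, THF, 0 °C→rt; then slow addition to PdCl2(dppf) (15 mol%), AsPh3, Cs2CO3, H2O, DMF/THF, rt, 2 mM
Reagents that add atoms: none
Why: 9-BBN hydroborates only the monosubstituted vinyl group (anti-Markovnikov), and the intramolecular B-alkyl Suzuki–Miyaura coupling with the alkenyl iodide closes the 14-membered ring at C12–C13 with retention of the E geometry.

Step 16
Reactants: 21 macrocyclic trans-lactone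
Product: 22 α-(dimethylaminomethyl) lactone
Conditions: LDA, THF, −78 °C; Me2N+=CH2 I−, −78 °C→rt
Reagents that add atoms: N,N-dimethylmethyleneiminium iodide C=[N+](C)C.[I-]
Why: Mannich reaction of the lactone lithium enolate with Eschenmoser's salt; attack anti to the C1–C14 bond gives the 15S epimer, a centre that is destroyed two steps later.

Step 17
Reactants: 22 α-(dimethylaminomethyl) lactone
Product: 23 trimethylammonium iodide
Conditions: MeI (excess), MeOH, rt; evaporate
Reagents that add atoms: iodomethane CI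
Why: Menshutkin quaternisation of the only basic nitrogen turns the amine into a leaving group.

Step 18
Reactants: 23 trimethylammonium iodide
Product: 24 α-methylene lactone TBS ether
Conditions: NaHCO3 (aq.), EtOAc, rt
Reagents that add atoms: none
Why: Hofmann-type E1cB elimination of trimethylamine from the β-ammonio lactone gives the exocyclic C15=C17 alkene under very mild base.

Step 19
Reactants: 24 α-methylene lactone TBS ether
Product: 25 C9 alcohol
Conditions: HF·pyridine, pyridine/THF, 0 °C→rt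
Reagents that add atoms: none
Why: fluoride-mediated desilylation; buffered HF·pyridine avoids conjugate addition to the α-methylene lactone and leaves C9 unchanged.

Step 20
Reactants: 25 C9 alcohol
Product: 26 target acetate
Conditions: Ac2O, pyridine, DMAP (cat.), CH2Cl2, 0 °C→rt
Reagents that add atoms: acetic anhydride CC(=O)OC(C)=O
Why: DMAP-catalysed acetylation of the secondary allylic alcohol with retention at C9 gives the target.

## Compound list
Rs = (1E,5E,7R,9E)-7-(tert-butyldimethylsilyloxy)-10-iodo-2,6-dimethylundeca-1,5,9-trien-1-yl.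

1 | geraniol, (2E)-3,7-dimethylocta-2,6-dien-1-ol | CC(C)=CCC/C(C)=C/CO | starting material
2 | 1-({[(2E)-3,7-dimethylocta-2,6-dien-1-yl]oxy}methyl)-4-methoxybenzene | COc1ccc(COC/C=C(\C)CCC=C(C)C)cc1 | intermediate
3 | (2E,6E)-8-[(4-methoxybenzyl)oxy]-2,6-dimethylocta-2,6-dien-1-ol | COc1ccc(COC/C=C(\C)CC/C=C(\C)CO)cc1 | intermediate
4 | (2E,6E)-8-[(4-methoxybenzyl)oxy]-2,6-dimethylocta-2,6-dienal | COc1ccc(COC/C=C(\C)CC/C=C(\C)C=O)cc1 | intermediate
5 | (4R,5E,9E)-11-[(4-methoxybenzyl)oxy]-5,9-dimethylundeca-5,9-dien-1-yn-4-ol | COc1ccc(COC/C=C(\C)CC/C=C(\C)[C@H](O)CC#C)cc1 | intermediate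
6 | tert-butyl{[(4R,5E,9E)-11-[(4-methoxybenzyl)oxy]-5,9-dimethylundeca-5,9-dien-1-yn-4-yl]oxy}dimethylsilane | COc1ccc(COC/C=C(\C)CC/C=C(\C)[C@H](O[Si](C)(C)C(C)(C)C)CC#C)cc1 | intermediate
7 | tert-butyl{[(5R,6E,10E)-12-[(4-methoxybenzyl)oxy]-6,10-dimethyldodeca-6,10-dien-2-yn-5-yl]oxy}dimethylsilane | COc1ccc(COC/C=C(\C)CC/C=C(\C)[C@H](O[Si](C)(C)C(C)(C)C)CC#CC)cc1 | intermediate
8 | chlorobis(cyclopentadienyl)[(2E,5R,6E,10E)-5-(tert-butyldimethylsilyloxy)-12-[(4-methoxybenzyl)oxy]-6,10-dimethyldodeca-2,6,10-trien-2-yl]zirconium (η5-Cp written σ-bonded) | COc1ccc(COC/C=C(\C)CC/C=C(\C)[C@H](O[Si](C)(C)C(C)(C)C)C/C=C(\C)[Zr](Cl)(C2C=CC=C2)C2C=CC=C2)cc1 | intermediate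
9 | tert-butyl{[(2E,5R,6E,10E)-2-iodo-12-[(4-methoxybenzyl)oxy]-6,10-dimethyldodeca-2,6,10-trien-5-yl]oxy}dimethylsilane | COc1ccc(COC/C=C(\C)CC/C=C(\C)[C@H](O[Si](C)(C)C(C)(C)C)C/C=C(\C)I)cc1 | intermediate
10 | (2E,6E,8R,10E)-8-(tert-butyldimethylsilyloxy)-11-iodo-3,7-dimethyldodeca-2,6,10-trien-1-ol | OC/C=C(\C)CC/C=C(\C)[C@H](O[Si](C)(C)C(C)(C)C)C/C=C(\C)I | intermediate
11 | (2E,6E,8R,10E)-8-(tert-butyldimethylsilyloxy)-11-iodo-3,7-dimethyldodeca-2,6,10-trienal | O=C/C=C(\C)CC/C=C(\C)[C@H](O[Si](C)(C)C(C)(C)C)C/C=C(\C)I | intermediate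
12 | (4R)-4-benzyl-1,3-oxazolidin-2-one | O=C1N[C@H](Cc2ccccc2)CO1 | starting material
13 | methyl 4-chloro-4-oxobutanoate | COC(=O)CCC(Cl)=O | starting material
14 | methyl 4-[(4R)-4-benzyl-2-oxo-1,3-oxazolidin-3-yl]-4-oxobutanoate | COC(=O)CCC(=O)N1[C@H](Cc2ccccc2)COC1=O | intermediate
15 | methyl (3R,4S,5E,9E,11R,13E)-3-{[(4R)-4-benzyl-2-oxo-1,3-oxazolidin-3-yl]carbonyl}-11-(tert-butyldimethylsilyloxy)-4-hydroxy-14-iodo-6,10-dimethylpentadeca-5,9,13-trienoate | COC(=O)C[C@@H](C(=O)N1[C@H](Cc2ccccc2)COC1=O)[C@@H](O)/C=C(\C)CC/C=C(\C)[C@H](O[Si](C)(C)C(C)(C)C)C/C=C(\C)I | intermediate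
16 | (4R)-4-benzyl-3-{[(2S,3R)-2-Rs-5-oxooxolan-3-yl]carbonyl}-1,3-oxazolidin-2-one (trans-lactone) | O=C1C[C@@H](C(=O)N2[C@H](Cc3ccccc3)COC2=O)[C@H](/C=C(\C)CC/C=C(\C)[C@H](O[Si](C)(C)C(C)(C)C)C/C=C(\C)I)O1 | intermediate
17 | (4S,5S)-4-(hydroxymethyl)-5-Rs-oxolan-2-one | O=C1C[C@@H](CO)[C@H](/C=C(\C)CC/C=C(\C)[C@H](O[Si](C)(C)C(C)(C)C)C/C=C(\C)I)O1 | intermediate
18 | (2S,3R)-2-Rs-5-oxooxolane-3-carbaldehyde | O=C1C[C@@H](C=O)[C@H](/C=C(\C)CC/C=C(\C)[C@H](O[Si](C)(C)C(C)(C)C)C/C=C(\C)I)O1 | intermediate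
19 | (4S,5R)-4-ethenyl-5-Rs-oxolan-2-one | O=C1C[C@@H](C=C)[C@H](/C=C(\C)CC/C=C(\C)[C@H](O[Si](C)(C)C(C)(C)C)C/C=C(\C)I)O1 | intermediate
20 | (4R,5R)-4-[2-(9-borabicyclo[3.3.1]nonan-9-yl)ethyl]-5-Rs-oxolan-2-one | O=C1C[C@@H](CCB2C3CCCC2CCC3)[C@H](/C=C(\C)CC/C=C(\C)[C@H](O[Si](C)(C)C(C)(C)C)C/C=C(\C)I)O1 | intermediate
21 | (1R,2R,9R,3E,7E,11E)-9-(tert-butyldimethylsilyloxy)-17-norcembra-3,7,11-trien-16,2-olide (14-membered ring trans-fused to the γ-lactone; CH2 at C15) | C1C(=O)O[C@H]2/C=C(\C)CC/C=C(\C)[C@H](O[Si](C)(C)C(C)(C)C)C/C=C(\C)CC[C@H]12 | intermediate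
22 | (1R,2R,9R,15S,3E,7E,11E)-9-(tert-butyldimethylsilyloxy)-17-(dimethylamino)cembra-3,7,11-trien-16,2-olide | CN(C)C[C@H]1C(=O)O[C@H]2/C=C(\C)CC/C=C(\C)[C@H](O[Si](C)(C)C(C)(C)C)C/C=C(\C)CC[C@H]12 | intermediate
23 | (1R,2R,9R,15S,3E,7E,11E)-9-(tert-butyldimethylsilyloxy)-17-(trimethylammonio)cembra-3,7,11-trien-16,2-olide iodide | C[N+](C)(C)C[C@H]1C(=O)O[C@H]2/C=C(\C)CC/C=C(\C)[C@H](O[Si](C)(C)C(C)(C)C)C/C=C(\C)CC[C@H]12.[I-] | intermediate
24 | (1R,2S,9R,3E,7E,11E)-9-(tert-butyldimethylsilyloxy)cembra-3,7,11,15(17)-tetraen-16,2-olide | C=C1C(=O)O[C@H]2/C=C(\C)CC/C=C(\C)[C@H](O[Si](C)(C)C(C)(C)C)C/C=C(\C)CC[C@H]12 | intermediate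
25 | (1R,2S,9R,3E,7E,11E)-9-hydroxycembra-3,7,11,15(17)-tetraen-16,2-olide | C=C1C(=O)O[C@H]2/C=C(\C)CC/C=C(\C)[C@H](O)C/C=C(\C)CC[C@H]12 | intermediate
26 | (1R,2S,9R,3E,7E,11E)-9-acetoxycembra-3,7,11,15(17)-tetraen-16,2-olide (CNP0129197.1) | C=C1C(=O)O[C@H]2/C=C(\C)CC/C=C(\C)[C@H](OC(C)=O)C/C=C(\C)CC[C@H]12 | target

## Step count and risk
Total step count: 20. Longest linear sequence: 19 steps (steps 1–9 and 11–20 from geraniol); step 10 is a one-step side branch.

Three steps most likely to fail: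

Step 15 (macrocyclisation). Oligomerisation, slow transmetalation or lactone saponification under aqueous base can erode the yield. The fallback sets out from 19 and comes back at 21, replacing the boron/aqueous-base manifold by a preformed alkylzinc under neutral anhydrous conditions. Vinyl lactone 19 is hydroborated with 9-BBN as before (borane 20) but oxidised with NaBO3·4H2O to the primary alcohol (4R,5R)-4-(2-hydroxyethyl)-5-Rs-oxolan-2-one F6. Iodination with I2/PPh3/imidazole gives the primary iodide (4S,5R)-4-(2-iodoethyl)-5-Rs-oxolan-2-one F7. Zinc insertion (Zn dust, LiCl, THF, rt; the alkenyl iodide does not insert) gives the alkylzinc iodide F8, which is added slowly to Pd2(dba)3/SPhos in THF/NMP for an intramolecular Negishi coupling that delivers 21.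

Step 4 (asymmetric propargylation). Enantioselectivity and the facial sense with this α-branched enal rest on analogy, and allenyl versus propargyl transfer could compete. The fallback sets out from 4 and comes back at 6, building the same centre by an auxiliary-controlled acetate aldol and a one-carbon homologation. The titanium enolate of commercial (S)-3-acetyl-4-isopropyl-1,3-thiazolidine-2-thione (TiCl4, iPr2NEt, CH2Cl2, −78 °C; chelated chair, diastereomers separable) adds to 4 to give the β-hydroxy thioimide F1 with the 3R (= C9 R) configuration. TBSOTf/2,6-lutidine gives the silyl ether F2. DIBAL-H (CH2Cl2, −78 °C) cleaves the auxiliary and gives the β-silyloxy aldehyde F3. Ohira–Bestmann homologation (dimethyl 1-diazo-2-oxopropylphosphonate, K2CO3, MeOH) converts F3 into alkyne 6.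

Step 12 (direct reductive removal of the auxiliary). Over-reduction of the γ-lactone or endocyclic cleavage of the oxazolidinone is possible. The fallback sets out from 16 and comes back at 17, using hydrolysis followed by chemoselective reduction of an activated acid. LiOH/H2O2 (THF/H2O, 0 °C), then acidification (the lactone re-closes), gives the lactone acid (2S,3R)-2-Rs-5-oxooxolane-3-carboxylic acid F4. Isobutyl chloroformate/N-methylmorpholine (THF, −15 °C) gives the mixed anhydride F5 (not isolated), which NaBH4/H2O reduces to 17 without touching the lactone or the alkenes.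

## Further compounds
F1 | step 4 | (3R,4E,8E)-3-hydroxy-1-[(4S)-4-isopropyl-2-thioxo-1,3-thiazolidin-3-yl]-10-[(4-methoxybenzyl)oxy]-4,8-dimethyldeca-4,8-dien-1-one | COc1ccc(COC/C=C(\C)CC/C=C(\C)[C@H](O)CC(=O)N2[C@@H](C(C)C)CSC2=S)cc1
F2 | step 4 | (3R,4E,8E)-3-(tert-butyldimethylsilyloxy)-1-[(4S)-4-isopropyl-2-thioxo-1,3-thiazolidin-3-yl]-10-[(4-methoxybenzyl)oxy]-4,8-dimethyldeca-4,8-dien-1-one | COc1ccc(COC/C=C(\C)CC/C=C(\C)[C@H](O[Si](C)(C)C(C)(C)C)CC(=O)N2[C@@H](C(C)C)CSC2=S)cc1
F3 | step 4 | (3R,4E,8E)-3-(tert-butyldimethylsilyloxy)-10-[(4-methoxybenzyl)oxy]-4,8-dimethyldeca-4,8-dienal | COc1ccc(COC/C=C(\C)CC/C=C(\C)[C@H](O[Si](C)(C)C(C)(C)C)CC=O)cc1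
F4 | step 12 | (2S,3R)-2-Rs-5-oxooxolane-3-carboxylic acid (Rs as in the compound list) | O=C1C[C@@H](C(=O)O)[C@H](/C=C(\C)CC/C=C(\C)[C@H](O[Si](C)(C)C(C)(C)C)C/C=C(\C)I)O1
F5 | step 12 | (2S,3R)-2-Rs-5-oxooxolane-3-carboxylic isobutyl carbonic anhydride | O=C1C[C@@H](C(=O)OC(=O)OCC(C)C)[C@H](/C=C(\C)CC/C=C(\C)[C@H](O[Si](C)(C)C(C)(C)C)C/C=C(\C)I)O1
F6 | step 15 | (4R,5R)-4-(2-hydroxyethyl)-5-Rs-oxolan-2-one | O=C1C[C@@H](CCO)[C@H](/C=C(\C)CC/C=C(\C)[C@H](O[Si](C)(C)C(C)(C)C)C/C=C(\C)I)O1
F7 | step 15 | (4S,5R)-4-(2-iodoethyl)-5-Rs-oxolan-2-one | O=C1C[C@@H](CCI)[C@H](/C=C(\C)CC/C=C(\C)[C@H](O[Si](C)(C)C(C)(C)C)C/C=C(\C)I)O1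
F8 | step 15 | iodido{2-[(3S,2R)-2-Rs-5-oxooxolan-3-yl]ethyl}zinc (same spatial arrangement as F7) | O=C1C[C@@H](CC[Zn]I)[C@H](/C=C(\C)CC/C=C(\C)[C@H](O[Si](C)(C)C(C)(C)C)C/C=C(\C)I)O1
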